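## Retrosynthetic overview

1. The target is the (2R,3R)-trans-3-methoxyflavanone. Rings A (5,6,7-trimethoxybenzo) and B (3,5-dihydroxy-4-methoxyphenyl) are bought as arenes; the pyranone ring C (O1–C2–C3–C4–C4a–C8a) is the only ring made and is closed last.
2. Ring C is cut at O1–C8a and C4–C4a: a formal [4+2] annulation of 3,4,5-trimethoxybenzyne (C4a≡C8a) with the four-atom unit O1–C2–C3–C4 of a β-silyloxy-α-methoxy ester.
3. Enabling feature: the C5 methoxy group of ring A sits next to C4a. In the aryne it steers the O1 alkoxide to C8a and leaves the carbanion on C4a, where the C4 ester must be attacked. C3–H is α to the C4 ketone of ring C, so C3 settles trans to the C2 aryl group by equilibration and only C2 has to be set beforehand.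
4. C2 comes from a Noyori transfer hydrogenation (dynamic kinetic resolution) of a β-keto ester, made by crossed Claisen condensation of the ring-B benzoate with methyl methoxyacetate (which brings C3, its OMe and C4).
5. The last step is hydrogenolysis of the two benzyl ethers on ring B.

Key step: step 7

Assumption: the 2,3-trans (diequatorial) isomer is taken to be the thermodynamic C3 epimer of a 2-aryl-3-methoxychroman-4-one, as in the 3-hydroxy (dihydroflavonol) series; compounds 1, 3 and 7 are taken to be commercial.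

## Route

Step 1
Reactants: 1 methyl 3,5-dihydroxy-4-methoxybenzoate
Product: 2 methyl 3,5-bis(benzyloxy)-4-methoxybenzoate
Conditions: BnBr (2.4 equiv), K2CO3, DMF, 60 °C
Reagents that add atoms: benzyl bromide BrCc1ccccc1
Why: Williamson ether synthesis on the two phenols; benzyl ethers survive base, hydride transfer and fluoride and are removed under neutral conditions at the end.

Step 2
Reactants: 2 methyl 3,5-bis(benzyloxy)-4-methoxybenzoate; 3 methyl methoxyacetate
Product: 4 methyl 3-[3,5-bis(benzyloxy)-4-methoxyphenyl]-2-methoxy-3-oxopropanoate (racemic)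
Conditions: LiHMDS (2.5 equiv), 3 (1.5 equiv), THF, −78 °C → 0 °C; then 1 M HCl
Reagents that add atoms: none
Why: Crossed Claisen condensation: the benzoate cannot enolise, the lithium enolate of 3 is acylated, and deprotonation of the doubly activated product by the second equivalent of base drives the reaction; the new C2 centre is stereolabile and needs no control.

Step 3
Reactants: 4 methyl 3-[3,5-bis(benzyloxy)-4-methoxyphenyl]-2-methoxy-3-oxopropanoate
Product: 5 methyl (2S,3R)-3-[3,5-bis(benzyloxy)-4-methoxyphenyl]-3-hydroxy-2-methoxypropanoate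
Conditions: RuCl(p-cymene)[(S,S)-TsDPEN] (1 mol%), HCO2H/Et3N (5:2), CH2Cl2, 30 °C
Reagents that add atoms: none
Why: Noyori asymmetric transfer hydrogenation with dynamic kinetic resolution: the α-methoxy β-keto ester racemises through its enol faster than it is reduced, and the Ru–H/N–H catalyst delivers hydride to one face of the aryl ketone to give the 3R carbinol (the future C2) as the syn ester; the (S,S) catalyst is the enantiomer expected from the aryl-ketone model, the antipode being used if the sense proves opposite.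

Step 4
Reactants: 5 methyl (2S,3R)-3-[3,5-bis(benzyloxy)-4-methoxyphenyl]-3-hydroxy-2-methoxypropanoate
Product: 6 methyl (2S,3R)-3-[3,5-bis(benzyloxy)-4-methoxyphenyl]-2-methoxy-3-[(trimethylsilyl)oxy]propanoate
Conditions: TMSCl (1.5 equiv), Et3N, CH2Cl2, 0 °C; filtered and used at once
Reagents that add atoms: chlorotrimethylsilane C[Si](C)(C)Cl
Why: O-silylation of the secondary alcohol, which stores the alkoxide in a form that fluoride can release without any proton source in the key step.

Step 5
Reactants: 7 3,4,5-trimethoxyphenol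
Product: 8 2-bromo-3,4,5-trimethoxyphenol
Conditions: NBS (1.0 equiv), CH2Cl2, −78 °C → 0 °C
Reagents that add atoms: N-bromosuccinimide O=C1CCC(=O)N1Br
Why: Electrophilic aromatic bromination; the para position is blocked and the two ortho positions are equivalent, so one equivalent of NBS should give a single monobromide.

Step 6
Reactants: 8 2-bromo-3,4,5-trimethoxyphenol
Product: 11 3,4,5-trimethoxy-2-(trimethylsilyl)phenyl trifluoromethanesulfonate, via (2-bromo-3,4,5-trimethoxyphenoxy)trimethylsilane 9 (not isolated), via lithium 2-silylphenolate 10 (not isolated)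
Conditions: HMDS, THF, 70 °C, then evaporation; n-BuLi, THF, −100 → −78 °C; Tf2O, −100 → −78 °C
Reagents that add atoms: hexamethyldisilazane C[Si](C)(C)N[Si](C)(C)C; trifluoromethanesulfonic anhydride O=S(=O)(OS(=O)(=O)C(F)(F)F)C(F)(F)F
Why: Standard sequence to o-silylaryl triflates: O-silylation, bromine–lithium exchange with retro-Brook (1,3 O→C) silyl migration, and O-triflation of the phenolate; the silyl group ends on the carbon flanked by OMe (the future C4a) and the triflate on the future C8a.

Step 7
Reactants: 6 methyl (2S,3R)-3-[3,5-bis(benzyloxy)-4-methoxyphenyl]-2-methoxy-3-[(trimethylsilyl)oxy]propanoate; 11 3,4,5-trimethoxy-2-(trimethylsilyl)phenyl trifluoromethanesulfonate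
Product: 15 (2R,3R)-2-[3,5-bis(benzyloxy)-4-methoxyphenyl]-3,5,6,7-tetramethoxychroman-4-one, via potassium alkoxide 12 (not isolated), via 3,4,5-trimethoxybenzyne 13 (not isolated), via cis-flavanone 14 (not isolated)
Conditions: KF (3 equiv), 18-crown-6 (3 equiv), THF, 0 °C → rt (6 added slowly to 11, 1.5 equiv); then DBU (10 mol%), rt
Reagents that add atoms: none
Why: Proposed new method: fluoride releases the alkoxide 12 from 6 and the aryne 13 from 11; the alkoxide oxygen adds to the aryne carbon remote from the flanking methoxy group (future C8a), and the carbanion formed next to that methoxy group (future C4a) attacks the methyl ester (future C4) and expels methoxide, which is silylated by a further molecule of 6 and so passes the alkoxide on. The closest known reaction type is the aryne annulation of salicylate esters to xanthones (phenoxide O-arylation, then acylation of the aryl anion by the ester) and related aryne σ-insertions; an aliphatic β-oxido ester has not been shown in this role. Ring C is closed by an intermolecular C–O bond formation followed by a 6-exo-trig acyl substitution, a formal [4+2] between the O1–C2–C3–C4 unit and the aryne. The C2–O bond is never broken, so the 3R carbinol of 6 becomes C2 (R) with retention; C3 first appears cis (14) and is equilibrated through the C4 enolate to the trans isomer 15, controlled by the equatorial C2 aryl group. The step needs regioselective addition to an unsymmetrical aryne, secured by the methoxy group next to the future C4a (aryne distortion and inductive stabilisation of the ortho carbanion, as in 3-methoxybenzyne), and acylation of the aryl anion in preference to protonation, secured by the aprotic release of the alkoxide from the silyl ether and the six-membered transition state.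

Step 8
Reactants: 15 (2R,3R)-2-[3,5-bis(benzyloxy)-4-methoxyphenyl]-3,5,6,7-tetramethoxychroman-4-one
Product: 16 (2R,3R)-2-(3,5-dihydroxy-4-methoxyphenyl)-3,5,6,7-tetramethoxychroman-4-one
Conditions: H2 (1 atm), 10% Pd/C, EtOAc/MeOH, rt
Reagents that add atoms: none
Why: Palladium-catalysed hydrogenolysis of the two benzyl aryl ethers; the methyl ethers, the aryl ketone and the ring C2–O1 bond should survive at 1 atm with monitoring, and no stereocentre is touched.

## Compound list

1 | methyl 3,5-dihydroxy-4-methoxybenzoate | COC(=O)c1cc(O)c(OC)c(O)c1 | starting material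
2 | methyl 3,5-bis(benzyloxy)-4-methoxybenzoate | COC(=O)c1cc(OCc2ccccc2)c(OC)c(OCc2ccccc2)c1 | intermediate
3 | methyl methoxyacetate | COCC(=O)OC | starting material
4 | methyl 3-[3,5-bis(benzyloxy)-4-methoxyphenyl]-2-methoxy-3-oxopropanoate (racemic) | COC(=O)C(OC)C(=O)c1cc(OCc2ccccc2)c(OC)c(OCc2ccccc2)c1 | intermediate
5 | methyl (2S,3R)-3-[3,5-bis(benzyloxy)-4-methoxyphenyl]-3-hydroxy-2-methoxypropanoate | COC(=O)[C@@H](OC)[C@H](O)c1cc(OCc2ccccc2)c(OC)c(OCc2ccccc2)c1 | intermediate
6 | methyl (2S,3R)-3-[3,5-bis(benzyloxy)-4-methoxyphenyl]-2-methoxy-3-[(trimethylsilyl)oxy]propanoate | COC(=O)[C@@H](OC)[C@H](O[Si](C)(C)C)c1cc(OCc2ccccc2)c(OC)c(OCc2ccccc2)c1 | intermediate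
7 | 3,4,5-trimethoxyphenol | COc1cc(O)cc(OC)c1OC | starting material
8 | 2-bromo-3,4,5-trimethoxyphenol | COc1cc(O)c(Br)c(OC)c1OC | intermediate
9 | (2-bromo-3,4,5-trimethoxyphenoxy)trimethylsilane | COc1cc(O[Si](C)(C)C)c(Br)c(OC)c1OC | intermediate
10 | lithium 3,4,5-trimethoxy-2-(trimethylsilyl)phenolate | COc1cc([O-])c([Si](C)(C)C)c(OC)c1OC.[Li+] | intermediate
11 | 3,4,5-trimethoxy-2-(trimethylsilyl)phenyl trifluoromethanesulfonate | COc1cc(OS(=O)(=O)C(F)(F)F)c([Si](C)(C)C)c(OC)c1OC | intermediate
12 | potassium (1R,2S)-1-[3,5-bis(benzyloxy)-4-methoxyphenyl]-2,3-dimethoxy-3-oxopropan-1-olate | COC(=O)[C@@H](OC)[C@H]([O-])c1cc(OCc2ccccc2)c(OC)c(OCc2ccccc2)c1.[K+] | intermediate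
13 | 3,4,5-trimethoxybenzyne (1,2-didehydro-3,4,5-trimethoxybenzene) | COC1=C(OC)C(OC)=CC#C1 | intermediate
14 | (2R,3S)-2-[3,5-bis(benzyloxy)-4-methoxyphenyl]-3,5,6,7-tetramethoxychroman-4-one (cis) | COc1cc2c(c(OC)c1OC)C(=O)[C@@H](OC)[C@@H](c1cc(OCc3ccccc3)c(OC)c(OCc3ccccc3)c1)O2 | intermediate
15 | (2R,3R)-2-[3,5-bis(benzyloxy)-4-methoxyphenyl]-3,5,6,7-tetramethoxychroman-4-one (trans) | COc1cc2c(c(OC)c1OC)C(=O)[C@H](OC)[C@@H](c1cc(OCc3ccccc3)c(OC)c(OCc3ccccc3)c1)O2 | intermediate
16 | (2R,3R)-2-(3,5-dihydroxy-4-methoxyphenyl)-3,5,6,7-tetramethoxychroman-4-one | COc1cc2c(c(OC)c1OC)C(=O)[C@H](OC)[C@@H](c1cc(O)c(OC)c(O)c1)O2 | target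

Total step count: 8. Longest linear sequence: 6 steps (1, 2, 3, 4, 7, 8).

## Steps most likely to fail

**Step 7 (Proposed new method).** After O-arylation the aryl anion may be protonated, or may abstract the C3 proton instead of attacking the ester, which leads to an open-chain aryl ether and β-elimination. The released alkoxide may also fragment by retro-aldol before it meets the aryne, with loss of material and of the C2 configuration. Finally, the C3 equilibration may be accompanied by base-induced opening of ring C.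

Fallback with known chemistry, setting out from 2 and returning at 15; ring C is then closed through the O1–C2 bond. Reduction of 2 (LiAlH4, THF, 0 °C) would give [3,5-bis(benzyloxy)-4-methoxyphenyl]methanol F1, and oxidation (MnO2, CH2Cl2) 3,5-bis(benzyloxy)-4-methoxybenzaldehyde F2. Commercial 1-(2-hydroxy-4,5,6-trimethoxyphenyl)ethan-1-one would be protected (MOMCl, NaH, DMF) as 1-[2-(methoxymethoxy)-4,5,6-trimethoxyphenyl]ethan-1-one F3. Claisen–Schmidt condensation of F3 with F2 (KOH, EtOH, rt) should give (E)-3-[3,5-bis(benzyloxy)-4-methoxyphenyl]-1-[2-(methoxymethoxy)-4,5,6-trimethoxyphenyl]prop-2-en-1-one F4. Juliá–Colonna epoxidation (poly-leucine of the handedness that gives the 2R,3S epoxide, urea–H2O2, DBU, THF) should give {(2R,3S)-3-[3,5-bis(benzyloxy)-4-methoxyphenyl]oxiran-2-yl}[2-(methoxymethoxy)-4,5,6-trimethoxyphenyl]methanone F5. HCl in MeOH (50 °C) removes the MOM group, and the freed phenol opens the epoxide at the benzylic carbon with inversion (6-endo) to (2R,3R)-2-[3,5-bis(benzyloxy)-4-methoxyphenyl]-3-hydroxy-5,6,7-trimethoxychroman-4-one F6. O-Methylation of the 3-OH under non-basic conditions (MeI, Ag2O, CH2Cl2, dark) then gives 15.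

**Step 2.** The methoxyacetate enolate may condense with itself faster than it is acylated by the hindered, electron-rich benzoate, giving low conversion and mixed Claisen products.

Fallback, setting out from 2 and returning at 4; the C3 methoxy group is then introduced by carbenoid O–H insertion. Saponification (LiOH, THF/H2O) would give 3,5-bis(benzyloxy)-4-methoxybenzoic acid F7, and activation with CDI (THF) [3,5-bis(benzyloxy)-4-methoxyphenyl](1H-imidazol-1-yl)methanone F8. Irreversible acylation of the lithium enolate of methyl acetate (LDA, THF, −78 °C) should give methyl 3-[3,5-bis(benzyloxy)-4-methoxyphenyl]-3-oxopropanoate F9. Diazo transfer (p-ABSA, Et3N, MeCN) would give methyl 3-[3,5-bis(benzyloxy)-4-methoxyphenyl]-2-diazo-3-oxopropanoate F10. Rhodium-catalysed O–H insertion into methanol (Rh2(OAc)4 1 mol%, MeOH, CH2Cl2, rt) then gives 4.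

**Step 5.** Electrophilic bromination of the very electron-rich phenol may run on to the dibromide or to oxidative demethylation (quinone formation).

Fallback, setting out from 7 and returning at 11, with no electrophilic halogenation; it replaces steps 5 and 6. Carbamoylation (i-PrNCO, Et3N cat., CH2Cl2) would give 3,4,5-trimethoxyphenyl N-(propan-2-yl)carbamate F11. Carbamate-directed ortho-lithiation and silylation (TBSOTf, TMEDA, Et2O; n-BuLi, −78 °C; TMSCl) at the position between the carbamate and a methoxy group should give 3,4,5-trimethoxy-2-(trimethylsilyl)phenyl N-(propan-2-yl)carbamate F12. Cleavage of the carbamate (Et2NH, DBU, MeCN, 40 °C) would give 3,4,5-trimethoxy-2-(trimethylsilyl)phenol F13, and triflation (Tf2O, pyridine, CH2Cl2, 0 °C) gives 11.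

## Further compounds

F1 | step 7 | [3,5-bis(benzyloxy)-4-methoxyphenyl]methanol | COc1c(OCc2ccccc2)cc(CO)cc1OCc1ccccc1
F2 | step 7 | 3,5-bis(benzyloxy)-4-methoxybenzaldehyde | COc1c(OCc2ccccc2)cc(C=O)cc1OCc1ccccc1
F3 | step 7 | 1-[2-(methoxymethoxy)-4,5,6-trimethoxyphenyl]ethan-1-one | CC(=O)c1c(OCOC)cc(OC)c(OC)c1OC
F4 | step 7 | (E)-3-[3,5-bis(benzyloxy)-4-methoxyphenyl]-1-[2-(methoxymethoxy)-4,5,6-trimethoxyphenyl]prop-2-en-1-one | COCOc1cc(OC)c(OC)c(OC)c1C(=O)/C=C/c1cc(OCc2ccccc2)c(OC)c(OCc2ccccc2)c1
F5 | step 7 | {(2R,3S)-3-[3,5-bis(benzyloxy)-4-methoxyphenyl]oxiran-2-yl}[2-(methoxymethoxy)-4,5,6-trimethoxyphenyl]methanone | COCOc1cc(OC)c(OC)c(OC)c1C(=O)[C@@H]1O[C@H]1c1cc(OCc2ccccc2)c(OC)c(OCc2ccccc2)c1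
F6 | step 7 | (2R,3R)-2-[3,5-bis(benzyloxy)-4-methoxyphenyl]-3-hydroxy-5,6,7-trimethoxychroman-4-one | COc1cc2c(c(OC)c1OC)C(=O)[C@H](O)[C@@H](c1cc(OCc3ccccc3)c(OC)c(OCc3ccccc3)c1)O2
F7 | step 2 | 3,5-bis(benzyloxy)-4-methoxybenzoic acid | COc1c(OCc2ccccc2)cc(C(=O)O)cc1OCc1ccccc1
F8 | step 2 | [3,5-bis(benzyloxy)-4-methoxyphenyl](1H-imidazol-1-yl)methanone | COc1c(OCc2ccccc2)cc(C(=O)n2ccnc2)cc1OCc1ccccc1
F9 | step 2 | methyl 3-[3,5-bis(benzyloxy)-4-methoxyphenyl]-3-oxopropanoate | COC(=O)CC(=O)c1cc(OCc2ccccc2)c(OC)c(OCc2ccccc2)c1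
F10 | step 2 | methyl 3-[3,5-bis(benzyloxy)-4-methoxyphenyl]-2-diazo-3-oxopropanoate | COC(=O)C(=[N+]=[N-])C(=O)c1cc(OCc2ccccc2)c(OC)c(OCc2ccccc2)c1
F11 | step 5 | 3,4,5-trimethoxyphenyl N-(propan-2-yl)carbamate | COc1cc(OC(=O)NC(C)C)cc(OC)c1OC
F12 | step 5 | 3,4,5-trimethoxy-2-(trimethylsilyl)phenyl N-(propan-2-yl)carbamate | COc1cc(OC(=O)NC(C)C)c([Si](C)(C)C)c(OC)c1OC
F13 | step 5 | 3,4,5-trimethoxy-2-(trimethylsilyl)phenol | COc1cc(O)c([Si](C)(C)C)c(OC)c1OC
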